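I started from a one-step world, substrate to target, where the reagent charge makes no difference to the yield. But two further steps let substrate meet reagent, and the earlier runs show what that costs.

in all of them: substrate 0.011 M
- dusk: reagent 1.1 equiv; run made earlier
- autumn: reagent 9.2 equiv; run made earlier
- oak: reagent 6.00 equiv; time 4.0 min
- ash: reagent 2.20 equiv; time 4.0 min
- maple: reagent 4.50 equiv; time 4.0 min
- larch: reagent 1.50 equiv; time 4.0 min
- cedar: reagent 1.00 equiv; time 4.0 min

- dusk (time / s: target / %, substrate / %): 30.0: 37.6, 6.4; 60.0: 44.2, 5.1; 90.0: 49.8, 2.1; 120: 50.7, 2.6
- autumn (time / s: target / %, substrate / %): 30.0: 6.5, 0.4; 60.0: 4.8, 1.0; 90.0: 8.1, 1.2; 120: 6.9, 0.4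

(standard deviation of a reading: 1 percentage point)

- the analysis behind the earlier runs scatters by 1 percentage point, standard deviation
- what may be going on: substrate + reagent <-> intermediate; substrate + reagent -> side product; substrate -> target

1. ranking by amount of target, in percent of the substrate charged, from high to low, at 4.0 min (oak / ash / maple / larch / cedar)
2. the amount of target, in percent of the substrate charged of the flask you put first, at 4.0 min
3. the amount of target, in percent of the substrate charged of the flask you put last, at 4.0 min

I took the even split as the zero of my scale. At some amount of free reagent, substrate goes equally to target and to capture by reagent. If each captured substrate costs one reagent, the target made is that amount times the logarithm of reagent charged over reagent left. From the dusk run's last reading I got 0.853 equivalents for this balance reagent, the free reagent at which the two ways run level, a selectivity factor. The autumn run, whose target readings averaged 6.58%, gave 0.614 equivalents, less than dusk.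

So I looked for which one cheats. Dusk's substrate began with a half-life near 7.56 s, yet it went only from 5.1% to 2.6% between 60.0 s and 120 s, while target rose 6.5 percentage points. Something was handing substrate back, so both figures belong to unfinished flasks. Autumn's target readings rose 2.1 points over the same span, less than dusk's, and I carried dusk's figure. It gave cedar 53.4% and oak 13.2%, both estimates that I expected to lie low, with target falling as reagent rises.

The forecast gave cedar > larch > ash > maple > oak, with cedar at 57% (52% to 64%) and oak at 11% (8% to 14%), holding that “the outcome is set by competition”. The flasks gave cedar > larch > ash > maple > oak, with cedar at 61.5% and oak at 14.7%.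

    substrate + reagent ⇌ intermediate (K = 530 L mol⁻¹, k = 9.41 L mol⁻¹ s⁻¹)
    substrate + reagent → side product (k = 4.55 L mol⁻¹ s⁻¹)
    substrate → target (k = 0.0543 s⁻¹)

In cedar at 4.00 min, the step to target used substrate 1.7 times as fast as the step to side product, with 62% of the reagent charge free, and the balance reagent over that free reagent gives 1.37. For the neighbour of cedar charged with 2.50 equiv of reagent, the balance reagent gives 28.3% of target, and that flask held 32.9% at 4.00 min, with 9.33% still as intermediate.

The earlier runs and the new flask were generated by integration from invented constants.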